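**Retrosynthetic overview**
1. The last bond made is the C(sp2)–C(sp3) bond at the α-carbon of the δ-lactone, by 9-BBN hydroboration of a terminal diene (ring fragment A) and B-alkyl Suzuki coupling with an α-iodo bis-lactone (fragment B).
2. Fragment A: the E trisubstituted alkene comes from Zr-catalysed carboalumination of a homopropargyl cyclohexene, itself made by propargylation of the allylic bromide derived from a cyclohexenyl ester.
3. Key disconnection: the trimethylcyclohexene ring has its only double bond (C1=C2, tetrasubstituted) between the gem-dimethyl carbon C6 and the C3 methylene, while C4 and C5 are bare CH2 groups. Cutting ring bonds C3–C4 and C5–C6 is therefore a retro-[4+2] to an acyclic dienyl ester plus ethylene; the chain carbon on C1 is held at the ester level to lower the diene LUMO.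
4. Fragment B from furan-3-carbaldehyde: Keck allylation (carbinol centre), singlet-oxygen conversion of the furan into a butenolide, CuH conjugate reduction (ring centre), acrylate ring-closing metathesis, α-iodination.
5. Ring order: cyclohexene (step 3), γ-lactone (steps 9 and 10, from the furan), δ-lactone (step 12).

Key step: step 3

Remark on the chemistry: the facial sense of the two ligand-controlled steps (8 and 10) is assumed as written; the antipodal ligand would be used if either sense proves opposite.

**Step 1**
Reactants: 1 acetone; 2 ethyl acetoacetate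
Product: 3 ethyl 2-acetyl-3-methylbut-2-enoate
Conditions: TiCl4, pyridine, THF, 0 °C → rt
Reagents that add atoms: none
Why: Knoevenagel condensation under Lehnert conditions, in which TiCl4 activates the ketone and binds the water formed so that even acetone condenses with the active methylene; no stereo element arises.

**Step 2**
Reactants: 3 ethyl 2-acetyl-3-methylbut-2-enoate
Product: 4 ethyl 3-methyl-2-(propan-2-ylidene)but-3-enoate
Conditions: Zn, CH2Br2, TiCl4, THF/CH2Cl2, 0 °C → rt
Reagents that add atoms: dibromomethane, BrCBr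
Why: Takai–Lombardo methylenation, a non-basic zinc–titanium methylene reagent that should convert the hindered, base-sensitive ketone into the 1,1-disubstituted alkene and leave the ester untouched.

**Step 3**
Reactants: 4 ethyl 3-methyl-2-(propan-2-ylidene)but-3-enoate; 5 ethylene
Product: 6 ethyl 2,6,6-trimethylcyclohex-1-ene-1-carboxylate
Conditions: ethylene (60 bar), BHT (cat.), toluene, 180 °C, steel autoclave
Reagents that add atoms: none
Why: Concerted suprafacial [4π+2π] Diels–Alder cycloaddition in which the two termini of diene 4 (the =CH2 carbon and the =CMe2 carbon) each bond to one carbon of ethylene, so that ring bonds C3–C4 and C5–C6 form together and the former central bond of the diene becomes the tetrasubstituted C1=C2 alkene. The closest known reaction type is the thermal Diels–Alder reaction of 2,3-disubstituted buta-1,3-dienes and of ester-bearing electron-poor dienes with ethylene under pressure. The cyclohexene ring closes by an intermolecular [4+2] cycloaddition, both σ bonds in one event; no stereocentre is formed, and the symmetry of ethylene removes any regiochemical question. The step needs chemoselectivity for cross-addition over dimerisation or polymerisation of the diene. This should be secured by the ester on the internal diene carbon, which lowers the diene LUMO toward ethylene, by the fully substituted termini, which make 4 a poor dienophile for itself, and by the large excess of ethylene with a radical inhibitor. The [1,5]-hydrogen shift open to the Z-methyl group of the CMe2 terminus is degenerate (it regenerates 4) and therefore harmless.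

**Step 4**
Reactants: 6 ethyl 2,6,6-trimethylcyclohex-1-ene-1-carboxylate
Product: 7 (2,6,6-trimethylcyclohex-1-en-1-yl)methanol
Conditions: LiAlH4, Et2O, 0 °C → reflux
Reagents that add atoms: none
Why: Hydride reduction of the hindered conjugated ester to the primary allylic alcohol (LiAlH4 ester reduction); the tetrasubstituted alkene is inert.

**Step 5**
Reactants: 7 (2,6,6-trimethylcyclohex-1-en-1-yl)methanol
Product: 8 2-(bromomethyl)-1,3,3-trimethylcyclohex-1-ene
Conditions: PBr3, pyridine (cat.), Et2O, −10 °C; used crude
Reagents that add atoms: phosphorus tribromide, BrP(Br)Br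
Why: PBr3 bromination of a primary allylic alcohol, in which allylic transposition is blocked because the alkene is tetrasubstituted and flanked by the quaternary carbon.

**Step 6**
Reactants: 8 2-(bromomethyl)-1,3,3-trimethylcyclohex-1-ene
Product: 10 2-(but-3-yn-1-yl)-1,3,3-trimethylcyclohex-1-ene, via silylalkyne 9 (not isolated)
Conditions: 1-(trimethylsilyl)propyne, n-BuLi, THF, −78 → −20 °C; add 8, −78 °C → rt; then K2CO3 (cat.), MeOH, rt
Reagents that add atoms: 1-(trimethylsilyl)propyne, CC#C[Si](C)(C)C
Why: SN2 alkylation of the silyl-capped propargyl lithium reagent by the reactive allylic bromide (the C-silyl group keeps the reaction at the propargylic carbon), followed by methanolysis of the C–Si bond in the same flask.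

**Step 7**
Reactants: 10 2-(but-3-yn-1-yl)-1,3,3-trimethylcyclohex-1-ene
Product: 12 1,3,3-trimethyl-2-[(3E)-3-methylhexa-3,5-dien-1-yl]cyclohex-1-ene, via alkenylalane 11 (not isolated)
Conditions: AlMe3, Cp2ZrCl2 (20 mol %), CH2Cl2, 0 °C → rt; then vinyl bromide, Pd(PPh3)4 (5 mol %), ZnCl2 (cat.), THF, rt
Reagents that add atoms: trimethylaluminium, C[Al](C)C; vinyl bromide, C=CBr
Why: Negishi zirconium-catalysed carboalumination adds methyl and aluminium syn across the terminal alkyne with aluminium at the terminus, which fixes the E geometry of the trisubstituted alkene, and the alkenylalane then cross-couples with vinyl bromide under Pd(PPh3)4 with retention (Negishi coupling).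

**Step 8**
Reactants: 13 furan-3-carbaldehyde
Product: 14 (1R)-1-(furan-3-yl)but-3-en-1-ol
Conditions: allyltributylstannane, (R)-BINOL (20 mol %), Ti(OiPr)4 (10 mol %), 4 Å MS, CH2Cl2, −20 °C
Reagents that add atoms: allyltributylstannane, C=CC[Sn](CCCC)(CCCC)CCCC
Why: Keck catalytic asymmetric allylation, in which the (R)-BINOL–titanium Lewis acid exposes one face of the heteroaryl aldehyde to the allylstannane and so sets the carbinol carbon (the future C6 of the pyranone) as R.

**Step 9**
Reactants: 14 (1R)-1-(furan-3-yl)but-3-en-1-ol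
Product: 16 4-[(1R)-1-hydroxybut-3-en-1-yl]furan-2(5H)-one, via hydroxybutenolide 15 (not isolated)
Conditions: O2, hν, tetraphenylporphyrin (cat.), i-Pr2NEt, CH2Cl2, −78 °C; then NaBH4, EtOH, 0 °C; then 1 M HCl
Reagents that add atoms: oxygen, O=O
Why: Singlet-oxygen [4+2] photooxygenation of the 3-substituted furan in which the hindered amine removes the less hindered C5–H of the endoperoxide, giving the β-substituted γ-hydroxybutenolide; NaBH4 then reduces its masked aldehyde and the Z-hydroxy acid relactonises. The carbinol centre is not involved and the monosubstituted alkene is inert to singlet oxygen.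

**Step 10**
Reactants: 16 4-[(1R)-1-hydroxybut-3-en-1-yl]furan-2(5H)-one
Product: 18 (4R)-4-[(1R)-1-hydroxybut-3-en-1-yl]oxolan-2-one, via silyl ether 17 (not isolated)
Conditions: Cu(OAc)2 (5 mol %), (S)-p-tol-BINAP (5 mol %), (EtO)2MeSiH (3 equiv), t-BuOH, toluene, 0 °C; then 1 M HCl (work-up)
Reagents that add atoms: none
Why: Copper hydride catalysed asymmetric conjugate reduction of a β-substituted butenolide, in which the ligand-bound CuH delivers hydride to one face of the β-carbon (catalyst control) to set the ring centre as R; the hydroxyl is silylated in the flask before reduction and freed on work-up, and the unactivated terminal alkene should not be reduced.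

**Step 11**
Reactants: 18 (4R)-4-[(1R)-1-hydroxybut-3-en-1-yl]oxolan-2-one
Product: 19 (1R)-1-[(3R)-5-oxooxolan-3-yl]but-3-en-1-yl prop-2-enoate
Conditions: acryloyl chloride, i-Pr2NEt, CH2Cl2, −40 → 0 °C
Reagents that add atoms: acryloyl chloride, C=CC(Cl)=O
Why: O-acylation of the secondary alcohol with an acid chloride and a hindered amine; without an alkoxide the neighbouring lactone should not migrate onto the carbinol oxygen, and no stereocentre is touched.

**Step 12**
Reactants: 19 (1R)-1-[(3R)-5-oxooxolan-3-yl]but-3-en-1-yl prop-2-enoate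
Product: 20 (6R)-6-[(3R)-5-oxooxolan-3-yl]-5,6-dihydro-2H-pyran-2-one
Conditions: second-generation Grubbs catalyst (H2IMes)(PCy3)Cl2Ru=CHPh (5 mol %), CH2Cl2 (0.005 M), 40 °C
Reagents that add atoms: none
Why: Ring-closing metathesis of the acrylate with the homoallylic terminal alkene gives the six-membered α,β-unsaturated lactone with loss of ethylene, the ring enforcing the cis alkene.

**Step 13**
Reactants: 20 (6R)-6-[(3R)-5-oxooxolan-3-yl]-5,6-dihydro-2H-pyran-2-one
Product: 21 (6R)-3-iodo-6-[(3R)-5-oxooxolan-3-yl]-5,6-dihydro-2H-pyran-2-one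
Conditions: I2, pyridine, CH2Cl2, 0 °C → rt
Reagents that add atoms: iodine, II
Why: Johnson α-iodination of an enoate (conjugate addition of pyridine, iodination of the resulting enolate, E1cB loss of pyridine), which touches only the α-carbon of the unsaturated lactone.

**Step 14**
Reactants: 12 1,3,3-trimethyl-2-[(3E)-3-methylhexa-3,5-dien-1-yl]cyclohex-1-ene; 21 (6R)-3-iodo-6-[(3R)-5-oxooxolan-3-yl]-5,6-dihydro-2H-pyran-2-one
Product: 23 (6R)-3-[(3E)-4-methyl-6-(2,6,6-trimethylcyclohex-1-en-1-yl)hex-3-en-1-yl]-6-[(3R)-5-oxooxolan-3-yl]-5,6-dihydro-2H-pyran-2-one, via alkylborane 22 (not isolated)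
Conditions: 9-BBN, THF, 0 °C → rt; then 21, PdCl2(dppf) (10 mol %), AsPh3, Cs2CO3, DMF/H2O, rt
Reagents that add atoms: none
Why: 9-BBN should add anti-Markovnikov to the monosubstituted terminus of the diene only (the tri- and tetrasubstituted alkenes are too hindered), and the homoallylic B-alkyl-9-BBN then undergoes B-alkyl Suzuki–Miyaura coupling with the α-iodo enoate, leaving both stereocentres and the E alkene untouched.

**Compound list**
1 | acetone | CC(C)=O | starting material
2 | ethyl acetoacetate | CCOC(=O)CC(C)=O | starting material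
3 | ethyl 2-acetyl-3-methylbut-2-enoate | CCOC(=O)C(C(C)=O)=C(C)C | intermediate
4 | ethyl 3-methyl-2-(propan-2-ylidene)but-3-enoate | CCOC(=O)C(=C(C)C)C(C)=C | intermediate
5 | ethylene | C=C | starting material
6 | ethyl 2,6,6-trimethylcyclohex-1-ene-1-carboxylate | CCOC(=O)C1=C(C)CCCC1(C)C | intermediate
7 | (2,6,6-trimethylcyclohex-1-en-1-yl)methanol | OCC1=C(C)CCCC1(C)C | intermediate
8 | 2-(bromomethyl)-1,3,3-trimethylcyclohex-1-ene | BrCC1=C(C)CCCC1(C)C | intermediate
9 | trimethyl[4-(2,6,6-trimethylcyclohex-1-en-1-yl)but-1-yn-1-yl]silane | C[Si](C)(C)C#CCCC1=C(C)CCCC1(C)C | intermediate (not isolated)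
10 | 2-(but-3-yn-1-yl)-1,3,3-trimethylcyclohex-1-ene | C#CCCC1=C(C)CCCC1(C)C | intermediate
11 | dimethyl[(1E)-2-methyl-4-(2,6,6-trimethylcyclohex-1-en-1-yl)but-1-en-1-yl]alumane | C[Al](C)/C=C(\C)CCC1=C(C)CCCC1(C)C | intermediate (not isolated)
12 | 1,3,3-trimethyl-2-[(3E)-3-methylhexa-3,5-dien-1-yl]cyclohex-1-ene | C=C/C=C(\C)CCC1=C(C)CCCC1(C)C | intermediate
13 | furan-3-carbaldehyde | O=Cc1ccoc1 | starting material
14 | (1R)-1-(furan-3-yl)but-3-en-1-ol | C=CC[C@@H](O)c1ccoc1 | intermediate
15 | 5-hydroxy-4-[(1R)-1-hydroxybut-3-en-1-yl]furan-2(5H)-one (C5 epimers) | C=CC[C@@H](O)C1=CC(=O)OC1O | intermediate (not isolated)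
16 | 4-[(1R)-1-hydroxybut-3-en-1-yl]furan-2(5H)-one | C=CC[C@@H](O)C1=CC(=O)OC1 | intermediate
17 | (4R)-4-[(1R)-1-{[diethoxy(methyl)silyl]oxy}but-3-en-1-yl]oxolan-2-one | C=CC[C@@H](O[Si](C)(OCC)OCC)[C@H]1COC(=O)C1 | intermediate (not isolated)
18 | (4R)-4-[(1R)-1-hydroxybut-3-en-1-yl]oxolan-2-one | C=CC[C@@H](O)[C@H]1COC(=O)C1 | intermediate
19 | (1R)-1-[(3R)-5-oxooxolan-3-yl]but-3-en-1-yl prop-2-enoate | C=CC[C@@H](OC(=O)C=C)[C@H]1COC(=O)C1 | intermediate
20 | (6R)-6-[(3R)-5-oxooxolan-3-yl]-5,6-dihydro-2H-pyran-2-one | O=C1C=CC[C@H]([C@H]2COC(=O)C2)O1 | intermediate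
21 | (6R)-3-iodo-6-[(3R)-5-oxooxolan-3-yl]-5,6-dihydro-2H-pyran-2-one | O=C1C(I)=CC[C@H]([C@H]2COC(=O)C2)O1 | intermediate
22 | 9-[(3E)-4-methyl-6-(2,6,6-trimethylcyclohex-1-en-1-yl)hex-3-en-1-yl]-9-borabicyclo[3.3.1]nonane | CC1=C(CC/C(C)=C/CCB2C3CCCC2CCC3)C(C)(C)CCC1 | intermediate (not isolated)
23 | (6R)-3-[(3E)-4-methyl-6-(2,6,6-trimethylcyclohex-1-en-1-yl)hex-3-en-1-yl]-6-[(3R)-5-oxooxolan-3-yl]-5,6-dihydro-2H-pyran-2-one | CC1=C(CC/C(C)=C/CCC2=CC[C@H]([C@H]3COC(=O)C3)OC2=O)C(C)(C)CCC1 | target

**Step count and risks**
Total step count: 14. Longest linear sequence: 8 steps (steps 1 to 7, then step 14); the other branch is steps 8 to 13, then step 14.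

Steps most likely to fail:

1. Step 3. The Z-methyl group at the CMe2 terminus twists the diene out of the s-cis geometry, so cycloaddition with the weak dienophile ethylene may be slower than thermal oligomerisation of the diene. The fallback sets out from 4 and returns at 6. Diene 4 is heated neat with phenyl vinyl sulfide, an electron-rich liquid ethylene surrogate, at 130 °C in an inverse-electron-demand Diels–Alder reaction. This should give ethyl 2,6,6-trimethyl-4-(phenylsulfanyl)cyclohex-1-ene-1-carboxylate F1, whose C–S bond is then removed by hydrogenolysis with Raney Ni in ethanol to give 6.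

2. Step 10. Facial selectivity may be poor if the ligand and the adjacent carbinol centre are mismatched; the copper alkoxide of the free hydroxyl may induce acyl migration to the regioisomeric lactone; the terminal alkene may be hydrocuprated. The fallback sets out from 14 and returns at 20; it locks the carbinol oxygen into the pyran ring before the reduction. Acetal exchange of 14 with acrolein dimethyl acetal (PPTS, toluene) should give 3-[(1R)-1-[(1-methoxyprop-2-en-1-yl)oxy]but-3-en-1-yl]furan F2. Ring-closing metathesis with second-generation Grubbs catalyst gives (2R)-2-(furan-3-yl)-6-methoxy-3,6-dihydro-2H-pyran F3. Photooxygenation and NaBH4 reduction as in step 9 give 4-[(2R)-6-methoxy-3,6-dihydro-2H-pyran-2-yl]furan-2(5H)-one F4. CuH reduction, now without a free hydroxyl or terminal alkene and with either ligand antipode open to screening, gives (4R)-4-[(2R)-6-methoxy-3,6-dihydro-2H-pyran-2-yl]oxolan-2-one F5. Oxidation of the allylic acetal with CrO3/H2SO4 in acetone then gives 20.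

3. Step 14. The conjugated diene may undergo double or 1,4-hydroboration, the lactones may open under aqueous carbonate, and the homoallyl–palladium intermediate may undergo β-hydride elimination. The fallback sets out from 10 (through alane 11) and returns at 23. Alane 11 is converted into its ate complex with n-BuLi and opened with ethylene oxide to give (3E)-4-methyl-6-(2,6,6-trimethylcyclohex-1-en-1-yl)hex-3-en-1-ol F6. I2, PPh3 and imidazole give 2-[(3E)-6-iodo-3-methylhex-3-en-1-yl]-1,3,3-trimethylcyclohex-1-ene F7. Zinc insertion (Zn dust, LiCl, THF) gives iodo[(3E)-4-methyl-6-(2,6,6-trimethylcyclohex-1-en-1-yl)hex-3-en-1-yl]zinc F8, which is joined to 21 by base-free Negishi coupling (Pd(PPh3)4, THF/DMA, rt) to give 23.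

**Further compounds**
F1 | step 3 | ethyl 2,6,6-trimethyl-4-(phenylsulfanyl)cyclohex-1-ene-1-carboxylate (racemic) | CCOC(=O)C1=C(C)CC(Sc2ccccc2)CC1(C)C
F2 | step 10 | 3-[(1R)-1-[(1-methoxyprop-2-en-1-yl)oxy]but-3-en-1-yl]furan (acetal epimers) | C=CC[C@@H](OC(OC)C=C)c1ccoc1
F3 | step 10 | (2R)-2-(furan-3-yl)-6-methoxy-3,6-dihydro-2H-pyran (C6 epimers) | COC1C=CC[C@H](c2ccoc2)O1
F4 | step 10 | 4-[(2R)-6-methoxy-3,6-dihydro-2H-pyran-2-yl]furan-2(5H)-one (acetal epimers) | COC1C=CC[C@H](C2=CC(=O)OC2)O1
F5 | step 10 | (4R)-4-[(2R)-6-methoxy-3,6-dihydro-2H-pyran-2-yl]oxolan-2-one (acetal epimers) | COC1C=CC[C@H]([C@H]2COC(=O)C2)O1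
F6 | step 14 | (3E)-4-methyl-6-(2,6,6-trimethylcyclohex-1-en-1-yl)hex-3-en-1-ol | OCC/C=C(\C)CCC1=C(C)CCCC1(C)C
F7 | step 14 | 2-[(3E)-6-iodo-3-methylhex-3-en-1-yl]-1,3,3-trimethylcyclohex-1-ene | ICC/C=C(\C)CCC1=C(C)CCCC1(C)C
F8 | step 14 | iodo[(3E)-4-methyl-6-(2,6,6-trimethylcyclohex-1-en-1-yl)hex-3-en-1-yl]zinc | I[Zn]CC/C=C(\C)CCC1=C(C)CCCC1(C)C
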